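(All runs were computed on assumed constants; noise was put on by code.)

3 questions are asked about one flask, and I carry one quantity through them.

common to all: D 0.31 M; Q 0.31 M
- Tuesday's: Z 0.186 M; E 18 mM; run made earlier
- Sunday's: Z 0.186 M; E 28 mM; run made earlier
- Monday's: Z 0.093 M; E 37 mM; run made earlier
- flask: Z 0.186 M; E 37 mM; time 10 d

| run | time / d | L / % | G / % | D / % |
|---|---|---|---|---|
| Tuesday's | 0.417 | 17.6 | 4.7 | 31.0 |
| Tuesday's | 1.25 | 22.7 | 6.0 | 27.5 |
| Tuesday's | 2.50 | 22.9 | 5.8 | 27.0 |
| Tuesday's | 3.00 | 23.5 | 6.0 | 25.9 |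
| Tuesday's | 5.00 | 23.9 | 6.9 | 27.4 |
| Tuesday's | 6.00 | 22.8 | 6.5 | 27.1 |
| Tuesday's | 8.00 | 23.3 | 6.3 | 26.5 |
| Sunday's | 1.25 | 23.8 | 6.7 | 27.3 |
| Sunday's | 2.50 | 22.7 | 5.8 | 26.5 |
| Sunday's | 3.00 | 22.9 | 6.7 | 26.2 |
| Sunday's | 5.00 | 23.4 | 5.7 | 26.1 |
| Sunday's | 6.00 | 23.9 | 6.6 | 25.9 |
| Sunday's | 8.00 | 23.3 | 6.1 | 26.6 |
| Monday's | 1.67 | 13.0 | 2.7 | 37.6 |
| Monday's | 3.00 | 12.0 | 2.4 | 38.1 |
| Monday's | 5.00 | 11.3 | 2.6 | 37.7 |
| Monday's | 6.00 | 11.6 | 2.5 | 38.2 |
| Monday's | 8.00 | 12.0 | 3.3 | 38.3 |

(scatter of a reading: 0.5 percentage points)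

- E is single-handed; D and Q are mirror images of each other, charged as a racemate, each of them at the stated concentration
- an excess is the difference of the two amounts in percent of their sum
- an excess is below zero if the other one leads

1. excess of L over G in the product at 12 h
2. excess of L over G in the product at 10 d
3. part of the D and Q charged together that has reacted at 10 d

1. I define the ceiling c as Z charged over D and Q charged together. For the flask c = 30.0%. Monday's run has c = 15.0%, and its sums of L and G average 14.7%, so I take Z as the limiting reagent and c as my upper bound on the part reacted in the flask.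

2. For a lower bound, one late sum of L and G is weak: Sunday's at 2.50 d reads 28.5%. Instead I replace the plateau by its mean over Tuesday's and Sunday's 10 sums from 2.50 d on: 29.5%, with a scatter of 0.22 percentage points. Two such scatters below the mean gives 29.1%, and both runs have the flask's charges of D, Q and Z, so I commit to the flask's part reacted lying between that and c.

3. The same readings give L a mean of 23.3%, so I expect an excess in the flask at 10 d of 57.7%.

4. At 12 h the flask's E times time is 2.46 times that of Tuesday's first reading, so I place it between that reading and the plateau. That first reading gives an excess of 57.8%, with a scatter of 3.7 points, and the plateau gives 57.7%, so I expect about that excess in the flask at 12 h.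

The forecast, on the ground “Z is the limiting reagent”, gives 58%, 57.5% and 29.8% in the order asked, and its part reacted stands inside my bracket.

The flask gives 57.8%, 57.5% and 29.5% in the order asked, the last below c by 0.5 points.

    Z + E + D → E + L (k = 0.0140 L² mol⁻² s⁻¹)
    Z + E + Q → E + G (k = 0.00300 L² mol⁻² s⁻¹)
    Z + E → J (k = 6.90 × 10⁻⁵ L mol⁻¹ s⁻¹)
    E ⇌ X (K = 0.810, k = 7.00 × 10⁻⁵ s⁻¹)

The half-life of Z by the step that makes L, 0.087 d at 0.0515 d, is short against 10 d, and in the flask at 10.0 d Z stands at 0% of its charge while 54% of the charged D and 87% of the charged Q remain . The same flask with 0.74 M of Z has c = 119%, and at 10 d it holds 20% of its Z, has reacted 89.9% and shows an excess of 11.2%.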